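**Plan**

Atom labels follow the farnesane skeleton: vinyl C1=C2, carbinol C3, chain C4–C5, ring C6–C11, methylidene carbon C15 on C7, bromine on C8 and C10, two methyl groups on C11.

Retrosynthesis: the C7=C15 double bond is masked as a C15 selenide, both C–Br bonds go back to C–O bonds of opposite configuration, C15 is detached from C7, and the ring is opened at C6–C11 and C9–C10. This works because C8 and C10 are 1,3-related heteroatom-bearing ring carbons on either side of C9, with the quaternary C11 directly beside C10: the six-membered ring is a reduced, brominated 4,4-dimethylcyclohexane-1,3-dione, made of an enone (C6–C9) and an isobutyrate unit (C10, C11).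

Forward: (S)-linalool is silylated and cut at its trisubstituted alkene to the C1–C6 aldehyde, and a Wittig reaction adds C7–C9 as an E-enone. The only ring is closed in one flask by Mukaiyama–Michael addition (C6–C11) and Claisen condensation (C9–C10). C15 is then attached at C7 and carried as CH2SePh while both carbonyls are reduced and both carbinols exchanged for bromine; the methylidene group is released last.

Stereochemistry: C3 comes from (S)-linalool; C6 from a chiral boron Lewis acid in the Michael addition. The C10 carbinol arises by axial hydride addition (cis to the side chain) and the C8 carbinol by equatorial attack of a bulky hydride (trans to the side chain); each is inverted by SN2 bromination.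

Key step: step 4

Assumption: the (S)-configured oxazaborolidinium catalyst is taken to direct the ketene acetal to the Re face of C6, by analogy with its behaviour toward other β-substituted enones; if the first correlation shows the opposite sense, the (R)-catalyst takes its place and nothing else changes.

**Route**

Step 1
Reactants: 1 (S)-linalool
Product: 2 triethyl{[(3S)-3,7-dimethylocta-1,6-dien-3-yl]oxy}silane
Conditions: Et3SiOTf, 2,6-lutidine, CH2Cl2, −78 °C to 0 °C
Reagents that add atoms: triethylsilyl trifluoromethanesulfonate, CC[Si](CC)(CC)OS(=O)(=O)C(F)(F)F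
Why: Silyl triflate silylation of a hindered tertiary alcohol under non-acidic conditions masks the ionisable tertiary allylic carbinol against the later bases, hydrides and phosphonium reagents and leaves C3 untouched.

Step 2
Reactants: 2 triethyl{[(3S)-3,7-dimethylocta-1,6-dien-3-yl]oxy}silane
Product: 4 (S)-4-methyl-4-(triethylsilyloxy)hex-5-enal, via secondary ozonide 3 (not isolated)
Conditions: O3 (1.0 equiv), CH2Cl2, −78 °C; then Me2S, −78 °C to rt
Reagents that add atoms: ozone, [O-][O+]=O
Why: Ozonolysis with reductive work-up, in which the electrophilic ozone consumes the electron-rich trisubstituted alkene much faster than the monosubstituted vinyl group, so that one equivalent should cleave only the isopropylidene end.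

Step 3
Reactants: 4 (S)-4-methyl-4-(triethylsilyloxy)hex-5-enal; 5 1-(triphenylphosphoranylidene)propan-2-one
Product: 6 (S,E)-7-methyl-7-(triethylsilyloxy)nona-3,8-dien-2-one
Conditions: toluene, 80 °C
Reagents that add atoms: none
Why: Wittig olefination with a ketone-stabilised ylide, which is E-selective and needs no added base that could enolise the aldehyde.

Step 4
Reactants: 6 (S,E)-7-methyl-7-(triethylsilyloxy)nona-3,8-dien-2-one; 7 1-methoxy-2-methyl-1-(trimethylsilyloxy)prop-1-ene
Product: 9 (R)-4,4-dimethyl-5-[(S)-3-methyl-3-(triethylsilyloxy)pent-4-enyl]cyclohexane-1,3-dione, via trimethylsilyl enol ether 8 (not isolated)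
Conditions: (S)-1-(2-methylphenyl)-3,3-diphenyltetrahydro-1H,3H-pyrrolo[1,2-c][1,3,2]oxazaborole (24 mol %) + HNTf2 (20 mol %), Ph3PO (25 mol %), toluene, −20 °C; then KOtBu (3 equiv), THF, 0 °C to rt; 1 M HCl to pH 4, 0 °C
Reagents that add atoms: none
Why: The cationic oxazaborolidinium Lewis acid binds the carbonyl oxygen of 6, the nucleophilic carbon of the tetrasubstituted ketene silyl acetal 7 adds to the β-carbon C6 and forms the C6–C11 bond together with the quaternary C11, and the silyl group ends on the enolate oxygen (relayed by Ph3PO) to give 8; KOtBu then cleaves the O–Si bond, the enolate equilibrates through tBuOH to the methyl-side enolate, and its carbon C9 attacks the ester carbon C10 with loss of methoxide. The closest known reaction type is the Michael–Claisen synthesis of dimedone-type cyclohexane-1,3-diones, here with the Michael half run as an oxazaborolidinium-catalysed enantioselective Mukaiyama–Michael addition of a ketene silyl acetal to an enone. The six-membered ring closes by a 6-(enolendo)-exo-trig acyl substitution (Claisen condensation) of the C9 enolate carbon on the ester carbonyl. C6 is the only new stereocentre and is controlled by the catalyst, which is taken to block the Si face of the bound E-enone so that 7 attacks the Re face and the ring carbon becomes R, while C3 is four bonds away and has no influence. The step needs 1,4- instead of 1,2-addition, which the soft, hindered silyl ketene acetal and carbonyl activation secure, and ring closure through C9 instead of C7, which follows because attack by C7 would give a strained cyclobutanone reversibly while the dione leaves the equilibrium as its stabilised enolate. The tertiary allylic silyl ether is protected from ionisation by keeping the oxazaborolidine in slight excess over HNTf2, so that no free acid is present, at −20 °C in toluene.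

Step 5
Reactants: 9 (R)-4,4-dimethyl-5-[(S)-3-methyl-3-(triethylsilyloxy)pent-4-enyl]cyclohexane-1,3-dione
Product: 10 (R)-6,6-dimethyl-5-[(S)-3-methyl-3-(triethylsilyloxy)pent-4-enyl]-3-(triisopropylsilyloxy)cyclohex-2-en-1-one
Conditions: iPr3SiOTf (1.05 equiv), Et3N, CH2Cl2, −78 °C to 0 °C
Reagents that add atoms: triisopropylsilyl trifluoromethanesulfonate, CC(C)[Si](C(C)C)(C(C)C)OS(=O)(=O)C(F)(F)F
Why: O-Silylation of a cyclic 1,3-dione to its vinylogous silyl ester, in which the bulky silyl group should go to the oxygen on C8 (CH2 neighbours only) and not to the oxygen on C10 beside the quaternary C11, leaving the C10 carbonyl as the only ketone and C7 as the only carbon with acidic hydrogens.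

Step 6
Reactants: 10 (R)-6,6-dimethyl-5-[(S)-3-methyl-3-(triethylsilyloxy)pent-4-enyl]-3-(triisopropylsilyloxy)cyclohex-2-en-1-one
Product: 12 (4S,5R)-4-[(dimethylamino)methyl]-6,6-dimethyl-5-[(S)-3-methyl-3-(triethylsilyloxy)pent-4-enyl]-3-(triisopropylsilyloxy)cyclohex-2-en-1-one, via lithium dienolate 11 (not isolated)
Conditions: LiN(iPr)2, THF, −78 °C; then [Me2N=CH2]I, −78 °C to 0 °C
Reagents that add atoms: N,N-dimethylmethyleneiminium iodide, C=[N+](C)C.[I-]
Why: γ-Deprotonation of a β-silyloxy enone that has no α′ hydrogen gives the extended dienolate, which is aminomethylated at its terminal carbon C7 (Mannich reaction with a preformed iminium salt, the product keeping the conjugated vinylogous ester), the electrophile entering trans to the C6 side chain at a centre that is reset in step 8.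

Step 7
Reactants: 12 (4S,5R)-4-[(dimethylamino)methyl]-6,6-dimethyl-5-[(S)-3-methyl-3-(triethylsilyloxy)pent-4-enyl]-3-(triisopropylsilyloxy)cyclohex-2-en-1-one
Product: 13 (1S,4S,5R)-4-[(dimethylamino)methyl]-6,6-dimethyl-5-[(S)-3-methyl-3-(triethylsilyloxy)pent-4-enyl]-3-(triisopropylsilyloxy)cyclohex-2-en-1-ol
Conditions: LiAlH4, Et2O, −78 °C to −20 °C; aq. NaOH work-up, crude product used directly
Reagents that add atoms: none
Why: 1,2-Reduction of the vinylogous ester carbonyl by LiAlH4 (first half of a Stork–Danheiser sequence), in which the small hydride adds axially to C10 from the face of the axial C6–H and away from the axial C11 methyl group, as in 4,4-dimethyl-3-oxo steroids, so that the new hydroxyl is equatorial and cis to the C6 side chain.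

Step 8
Reactants: 13 (1S,4S,5R)-4-[(dimethylamino)methyl]-6,6-dimethyl-5-[(S)-3-methyl-3-(triethylsilyloxy)pent-4-enyl]-3-(triisopropylsilyloxy)cyclohex-2-en-1-ol
Product: 16 (2R,3R,5S)-5-hydroxy-4,4-dimethyl-3-[(S)-3-methyl-3-(triethylsilyloxy)pent-4-enyl]-2-[(phenylselanyl)methyl]cyclohexan-1-one, via methiodide 14 (not isolated), via enone 15 (not isolated)
Conditions: MeI, THF, rt, then evaporation; Bu4NF (1.1 equiv), THF, −20 °C to 0 °C; then PhSeH (1.5 equiv), 0 °C to rt
Reagents that add atoms: benzeneselenol, [SeH]c1ccccc1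
Why: N-Methylation makes the amine a leaving group, fluoride cleaves the silyl enol ether to the C8 ketone without acid (acid would ionise the allylic C10–O bond, the usual Stork–Danheiser outcome), the β-ammonio ketone loses trimethylamine by E1cB elimination (Mannich-base route to an α-methylene ketone), and the reactive enone 15 is trapped at once by conjugate addition of benzeneselenol, which masks C15 as a selenide and, after equilibration at the enolisable C7, should leave the CH2SePh group equatorial and trans to the C6 side chain.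

Step 9
Reactants: 16 (2R,3R,5S)-5-hydroxy-4,4-dimethyl-3-[(S)-3-methyl-3-(triethylsilyloxy)pent-4-enyl]-2-[(phenylselanyl)methyl]cyclohexan-1-one
Product: 17 (1S,3S,5R,6R)-4,4-dimethyl-5-[(S)-3-methyl-3-(triethylsilyloxy)pent-4-enyl]-6-[(phenylselanyl)methyl]cyclohexane-1,3-diol
Conditions: LiB(sBu)3H (2.2 equiv), THF, −78 °C; aq. NH4Cl (non-oxidative work-up)
Reagents that add atoms: none
Why: Reduction with a bulky trialkylborohydride under steric approach control: in the chair that carries the C6 side chain and the C7 CH2SePh group equatorial the reagent attacks the C8 carbonyl from the equatorial direction, as with 2-alkylcyclohexanones, so that the new hydroxyl is axial, trans to the side chain and anti to C10–OH, the first equivalent only deprotonating the C10 hydroxyl.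

Step 10
Reactants: 17 (1S,3S,5R,6R)-4,4-dimethyl-5-[(S)-3-methyl-3-(triethylsilyloxy)pent-4-enyl]-6-[(phenylselanyl)methyl]cyclohexane-1,3-diol
Product: 18 triethyl{[(3S)-5-[(1R,3R,5R,6S)-3,5-dibromo-2,2-dimethyl-6-[(phenylselanyl)methyl]cyclohexyl]-3-methylpent-1-en-3-yl]oxy}silane
Conditions: CBr4 (4 equiv), PPh3 (4 equiv), 2,6-lutidine, toluene, 0 °C to 60 °C
Reagents that add atoms: tetrabromomethane, BrC(Br)(Br)Br
Why: Appel reaction at both carbinols, each an SN2 displacement of an alkoxyphosphonium group by bromide with inversion: the axial C8 group is displaced first from the equatorial side to give the bromide cis to the side chain, after which bromide can reach the neopentyl C10 along the axial line opposite its equatorial leaving group (no antiperiplanar hydrogen for E2) to give the bromide trans to the side chain, and with C7 still sp3 there is no SN2′ path at C8.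

Step 11
Reactants: 18 triethyl{[(3S)-5-[(1R,3R,5R,6S)-3,5-dibromo-2,2-dimethyl-6-[(phenylselanyl)methyl]cyclohexyl]-3-methylpent-1-en-3-yl]oxy}silane
Product: 20 triethyl{[(3S)-5-[(1S,3R,5R)-3,5-dibromo-2,2-dimethyl-6-methylidenecyclohexyl]-3-methylpent-1-en-3-yl]oxy}silane, via selenoxide 19 (not isolated)
Conditions: H2O2 (30 % aq.), NaHCO3, THF, 0 °C; then iPr2NH, rt to 40 °C
Reagents that add atoms: none
Why: Oxidation to the selenoxide and thermal syn-elimination: selenium sits on C15 and the only β-hydrogen is on C7, so the C7=C15 double bond can form in one position only and the allylic C8 bromide arises without meeting bromide ion or phosphine, the amine and gentle warming answering the slower elimination of a primary selenoxide.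

Step 12
Reactants: 20 triethyl{[(3S)-5-[(1S,3R,5R)-3,5-dibromo-2,2-dimethyl-6-methylidenecyclohexyl]-3-methylpent-1-en-3-yl]oxy}silane
Product: 21 (3S)-5-[(1S,3R,5R)-3,5-dibromo-2,2-dimethyl-6-methylidenecyclohexyl]-3-methylpent-1-en-3-ol
Conditions: Et3N·3HF, MeCN, 0 °C to rt
Reagents that add atoms: none
Why: Fluoride-induced cleavage of the tertiary triethylsilyl ether with an acidic fluoride source whose amine is fully protonated, so that neither elimination nor substitution at the allylic C8 bromide is expected and no stereocentre is touched.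

**Compound list**

1 | (S)-linalool, (3S)-3,7-dimethylocta-1,6-dien-3-ol | C=C[C@@](C)(O)CCC=C(C)C | starting material
2 | triethyl{[(3S)-3,7-dimethylocta-1,6-dien-3-yl]oxy}silane | C=C[C@@](C)(O[Si](CC)(CC)CC)CCC=C(C)C | intermediate
3 | 3,3-dimethyl-5-[(S)-3-methyl-3-(triethylsilyloxy)pent-4-enyl]-1,2,4-trioxolane (secondary ozonide, both epimers at the acetal carbon, not isolated) | C=C[C@@](C)(O[Si](CC)(CC)CC)CCC1OOC(C)(C)O1 | intermediate
4 | (S)-4-methyl-4-(triethylsilyloxy)hex-5-enal | C=C[C@@](C)(O[Si](CC)(CC)CC)CCC=O | intermediate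
5 | 1-(triphenylphosphoranylidene)propan-2-one | CC(=O)C=P(c1ccccc1)(c1ccccc1)c1ccccc1 | starting material
6 | (S,E)-7-methyl-7-(triethylsilyloxy)nona-3,8-dien-2-one | C=C[C@@](C)(O[Si](CC)(CC)CC)CC/C=C/C(C)=O | intermediate
7 | 1-methoxy-2-methyl-1-(trimethylsilyloxy)prop-1-ene | COC(O[Si](C)(C)C)=C(C)C | starting material
8 | methyl (3R,6S)-2,2,6-trimethyl-6-(triethylsilyloxy)-3-[2-(trimethylsilyloxy)prop-1-enyl]oct-7-enoate (enol ether geometry not defined, not isolated) | C=C[C@@](C)(O[Si](CC)(CC)CC)CC[C@H](C=C(C)O[Si](C)(C)C)C(C)(C)C(=O)OC | intermediate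
9 | (R)-4,4-dimethyl-5-[(S)-3-methyl-3-(triethylsilyloxy)pent-4-enyl]cyclohexane-1,3-dione | C=C[C@@](C)(O[Si](CC)(CC)CC)CC[C@@H]1CC(=O)CC(=O)C1(C)C | intermediate
10 | (R)-6,6-dimethyl-5-[(S)-3-methyl-3-(triethylsilyloxy)pent-4-enyl]-3-(triisopropylsilyloxy)cyclohex-2-en-1-one | C=C[C@@](C)(O[Si](CC)(CC)CC)CC[C@@H]1CC(O[Si](C(C)C)(C(C)C)C(C)C)=CC(=O)C1(C)C | intermediate
11 | lithium (5R)-6,6-dimethyl-5-[(S)-3-methyl-3-(triethylsilyloxy)pent-4-enyl]-3-(triisopropylsilyloxy)cyclohexa-1,3-dien-1-olate (not isolated) | C=C[C@@](C)(O[Si](CC)(CC)CC)CC[C@@H]1C=C(O[Si](C(C)C)(C(C)C)C(C)C)C=C([O-])C1(C)C.[Li+] | intermediate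
12 | (4S,5R)-4-[(dimethylamino)methyl]-6,6-dimethyl-5-[(S)-3-methyl-3-(triethylsilyloxy)pent-4-enyl]-3-(triisopropylsilyloxy)cyclohex-2-en-1-one | C=C[C@@](C)(O[Si](CC)(CC)CC)CC[C@@H]1[C@@H](CN(C)C)C(O[Si](C(C)C)(C(C)C)C(C)C)=CC(=O)C1(C)C | intermediate
13 | (1S,4S,5R)-4-[(dimethylamino)methyl]-6,6-dimethyl-5-[(S)-3-methyl-3-(triethylsilyloxy)pent-4-enyl]-3-(triisopropylsilyloxy)cyclohex-2-en-1-ol | C=C[C@@](C)(O[Si](CC)(CC)CC)CC[C@@H]1[C@@H](CN(C)C)C(O[Si](C(C)C)(C(C)C)C(C)C)=C[C@H](O)C1(C)C | intermediate
14 | 1-[(1S,4S,6R)-4-hydroxy-5,5-dimethyl-6-[(S)-3-methyl-3-(triethylsilyloxy)pent-4-enyl]-2-(triisopropylsilyloxy)cyclohex-2-en-1-yl]-N,N,N-trimethylmethanaminium iodide (not isolated) | C=C[C@@](C)(O[Si](CC)(CC)CC)CC[C@@H]1[C@@H](C[N+](C)(C)C)C(O[Si](C(C)C)(C(C)C)C(C)C)=C[C@H](O)C1(C)C.[I-] | intermediate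
15 | (3S,5S)-5-hydroxy-4,4-dimethyl-2-methylidene-3-[(S)-3-methyl-3-(triethylsilyloxy)pent-4-enyl]cyclohexan-1-one (not isolated) | C=C[C@@](C)(O[Si](CC)(CC)CC)CC[C@@H]1C(=C)C(=O)C[C@H](O)C1(C)C | intermediate
16 | (2R,3R,5S)-5-hydroxy-4,4-dimethyl-3-[(S)-3-methyl-3-(triethylsilyloxy)pent-4-enyl]-2-[(phenylselanyl)methyl]cyclohexan-1-one | C=C[C@@](C)(O[Si](CC)(CC)CC)CC[C@@H]1[C@@H](C[Se]c2ccccc2)C(=O)C[C@H](O)C1(C)C | intermediate
17 | (1S,3S,5R,6R)-4,4-dimethyl-5-[(S)-3-methyl-3-(triethylsilyloxy)pent-4-enyl]-6-[(phenylselanyl)methyl]cyclohexane-1,3-diol | C=C[C@@](C)(O[Si](CC)(CC)CC)CC[C@@H]1[C@@H](C[Se]c2ccccc2)[C@@H](O)C[C@H](O)C1(C)C | intermediate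
18 | triethyl{[(3S)-5-[(1R,3R,5R,6S)-3,5-dibromo-2,2-dimethyl-6-[(phenylselanyl)methyl]cyclohexyl]-3-methylpent-1-en-3-yl]oxy}silane | C=C[C@@](C)(O[Si](CC)(CC)CC)CC[C@@H]1[C@@H](C[Se]c2ccccc2)[C@H](Br)C[C@@H](Br)C1(C)C | intermediate
19 | triethyl{[(3S)-5-[(1R,3R,5R,6S)-3,5-dibromo-2,2-dimethyl-6-[(phenylseleninyl)methyl]cyclohexyl]-3-methylpent-1-en-3-yl]oxy}silane (both configurations at selenium, not isolated) | C=C[C@@](C)(O[Si](CC)(CC)CC)CC[C@@H]1[C@@H](C[Se](=O)c2ccccc2)[C@H](Br)C[C@@H](Br)C1(C)C | intermediate
20 | triethyl{[(3S)-5-[(1S,3R,5R)-3,5-dibromo-2,2-dimethyl-6-methylidenecyclohexyl]-3-methylpent-1-en-3-yl]oxy}silane | C=C[C@@](C)(O[Si](CC)(CC)CC)CC[C@@H]1C(=C)[C@H](Br)C[C@@H](Br)C1(C)C | intermediate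
21 | (3S)-5-[(1S,3R,5R)-3,5-dibromo-2,2-dimethyl-6-methylidenecyclohexyl]-3-methylpent-1-en-3-ol | C=C[C@@](C)(O)CC[C@@H]1C(=C)[C@H](Br)C[C@@H](Br)C1(C)C | target

**Step count and risks**

Total step count: 12. Longest linear sequence: 12 steps (1 to 21).

The three steps most likely to fail:

Step 10. Substitution at the neopentyl C10 is slow, so syn-elimination of the alkoxyphosphonium group, migration of the C11–C6 bond with ring contraction, or E2 at C8 through the hydrogens antiperiplanar to the axial leaving group may take over. The fallback separates activation from displacement and sets out from 17. Tf2O and pyridine in CH2Cl2 at −60 °C should give the 1,3-bis(trifluoromethanesulfonate) F1. Bu4NBr in toluene from −40 °C to room temperature then displaces first the C8 and then the C10 sulfonate, each with inversion (SN2 on a sulfonate by a poorly solvated bromide in a non-ionising solvent, with no heating). The route is rejoined at 18.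

Step 11. The syn-elimination of a primary selenoxide is slow, which leaves time for reduction back to the selenide, addition of the selenenic acid to the new alkene, or allylic transposition of the C8 bromide on warming. The fallback forms the allylic bromide by substitution instead and sets out from 15, which is isolated by running step 8 without benzeneselenol. Me4NBH(OAc)3 in MeCN/AcOH at −25 °C (hydroxyl-directed reduction, hydride delivered from the C10 oxygen) should give the allylic anti-diol F2. tBuCOCl and pyridine acylate the allylic C8 hydroxyl to give the pivalate F3, the hydroxyl beside C11 staying free. CBr4/PPh3 in toluene at 60 °C inverts C10 to the bromide F4. iBu2AlH at −78 °C frees the allylic alcohol F5. CBr4/PPh3 in CH2Cl2 at −30 °C inverts C8, and the route is rejoined at 20.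

Step 4. Facial selectivity at C6 may be poor with this acyclic enone, or the cationic boron Lewis acid may ionise the tertiary allylic silyl ether. The fallback activates the nucleophile instead of the enone and sets out from 6 and 7. LiOAc (10 mol %) in DMF at −20 °C (Lewis-base-catalysed Mukaiyama–Michael addition) should give 8 together with its C3 epimer, the silyl enol ether F6 (not isolated). KOtBu as in step 4 gives 9 and the epimeric dione F7. Silylation as in step 5 gives 10 and the epimeric vinylogous silyl ester F8, which is removed by preparative HPLC on a chiral stationary phase. The route is rejoined at 10.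

**Further compounds**

F1 | step 10 | (1S,3S,5R,6R)-4,4-dimethyl-5-[(S)-3-methyl-3-(triethylsilyloxy)pent-4-enyl]-6-[(phenylselanyl)methyl]cyclohexane-1,3-diyl bis(trifluoromethanesulfonate) | C=C[C@@](C)(O[Si](CC)(CC)CC)CC[C@@H]1[C@@H](C[Se]c2ccccc2)[C@@H](OS(=O)(=O)C(F)(F)F)C[C@H](OS(=O)(=O)C(F)(F)F)C1(C)C
F2 | step 11 | (1S,3S,5S)-4,4-dimethyl-6-methylidene-5-[(S)-3-methyl-3-(triethylsilyloxy)pent-4-enyl]cyclohexane-1,3-diol | C=C[C@@](C)(O[Si](CC)(CC)CC)CC[C@@H]1C(=C)[C@@H](O)C[C@H](O)C1(C)C
F3 | step 11 | (1S,3S,5S)-5-hydroxy-4,4-dimethyl-2-methylidene-3-[(S)-3-methyl-3-(triethylsilyloxy)pent-4-enyl]cyclohexyl 2,2-dimethylpropanoate | C=C[C@@](C)(O[Si](CC)(CC)CC)CC[C@@H]1C(=C)[C@@H](OC(=O)C(C)(C)C)C[C@H](O)C1(C)C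
F4 | step 11 | (1S,3R,5R)-5-bromo-4,4-dimethyl-2-methylidene-3-[(S)-3-methyl-3-(triethylsilyloxy)pent-4-enyl]cyclohexyl 2,2-dimethylpropanoate | C=C[C@@](C)(O[Si](CC)(CC)CC)CC[C@@H]1C(=C)[C@@H](OC(=O)C(C)(C)C)C[C@@H](Br)C1(C)C
F5 | step 11 | (1S,3R,5R)-5-bromo-4,4-dimethyl-2-methylidene-3-[(S)-3-methyl-3-(triethylsilyloxy)pent-4-enyl]cyclohexan-1-ol | C=C[C@@](C)(O[Si](CC)(CC)CC)CC[C@@H]1C(=C)[C@@H](O)C[C@@H](Br)C1(C)C
F6 | step 4 | methyl (3S,6S)-2,2,6-trimethyl-6-(triethylsilyloxy)-3-[2-(trimethylsilyloxy)prop-1-enyl]oct-7-enoate | C=C[C@@](C)(O[Si](CC)(CC)CC)CC[C@@H](C=C(C)O[Si](C)(C)C)C(C)(C)C(=O)OC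
F7 | step 4 | (S)-4,4-dimethyl-5-[(S)-3-methyl-3-(triethylsilyloxy)pent-4-enyl]cyclohexane-1,3-dione | C=C[C@@](C)(O[Si](CC)(CC)CC)CC[C@H]1CC(=O)CC(=O)C1(C)C
F8 | step 4 | (S)-6,6-dimethyl-5-[(S)-3-methyl-3-(triethylsilyloxy)pent-4-enyl]-3-(triisopropylsilyloxy)cyclohex-2-en-1-one | C=C[C@@](C)(O[Si](CC)(CC)CC)CC[C@H]1CC(O[Si](C(C)C)(C(C)C)C(C)C)=CC(=O)C1(C)C
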